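Compare one level of first end groups with what each flask offers, then charge the next run by that comparison.

    second end groups → decomposed reagent (k1 = 0.213 s⁻¹, Ea1 = 96.0 kJ mol⁻¹)
    links ⇌ isomer of the product (K2 = 1.30, k2 = 0.540 s⁻¹, Ea2 = 85.0 kJ mol⁻¹, ΔH2 = −63.0 kJ mol⁻¹)
    second end groups + third end groups → links of the second sort (k3 = 10.4 M⁻¹ s⁻¹, Ea3 = 71.0 kJ mol⁻¹)
    first end groups + second end groups → links (k4 = 1010 M⁻¹ s⁻¹, Ea4 = 46.0 kJ mol⁻¹)
    second end groups → decomposition product (k5 = 5.38 × 10⁻⁴ s⁻¹, Ea5 = 104 kJ mol⁻¹)
    (constants at 110 °C)

| flask | first end groups | second end groups | third end groups | temperature | time | remark |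
|---|---|---|---|---|---|---|
| spring | 1.0 mM | 1.02 equiv | 1.00 equiv | 110 °C | 10 s | everything together at the start |
| midnight | 1.0 mM (fed, over 6.0 s) | 1.02 equiv | 1.00 equiv | 110 °C | 10 s | all else is in the flask from the start; the feed brings no volume worth counting |
| noon | 1.0 mM | 1.02 equiv | 1.00 equiv |  | 10 s | everything together at the start at 90 °C, warmed to 110 °C at 6.0 s |
| dusk | 1.0 mM (fed, over 6.0 s) | 1.02 equiv | 1.00 equiv |  | 10 s | the addition at 90 °C, then warmed to 110 °C; the feed brings no volume worth counting |

- the constants hold at 110 °C; other temperatures follow from the activation energies and enthalpies

- the flask with the highest amount of links, in percent of the first end groups charged ("all alike" if they lie within 1.5 percentage points) (spring / midnight / noon / dusk / all alike)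
- final links, as a percentage of the first end groups charged, in spring
- final links, as a percentage of the first end groups charged, in midnight
- final links, as a percentage of the first end groups charged, in noon
- final links, as a percentage of the first end groups charged, in dusk

1. Second end groups couple at a rate proportional to first end groups, but they decompose at a rate that does not depend on them. The other exits are slower than decomposition at 110 °C: 0.0104 s⁻¹ and 5.38 × 10⁻⁴ s⁻¹ against 0.213 s⁻¹. So use the break-even level, k1/k4, the level of first end groups at which second end groups couple as fast as they decompose: 0.211 mM at 110 °C.

2. Replace the falling curve of first end groups by a mean level, 0.500 mM for a full charge. The coupled share of second end groups (the selectivity) is then mean/(mean + break-even), which gives 70.3% in spring. That is 71.7% of the first end groups charged.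

3. Links and isomer relax with a half-life of 0.726 s, shorter than 10 s. So I split the coupled amount by K2, which gives 31.2% links for spring.

4. At 90 °C the break-even level is 0.0888 mM, lower than at 110 °C. The share rises to 84.9%, worth 37.7% links if every coupling ran cold. In noon some reagent meets the hot level after warming, so I place noon between my two figures.

5. Second end groups decompose at 110 °C with a half-life of 3.25 s, shorter than the feed of 6.0 s. In midnight, then, the reagent meets a mean level below 0.500 mM, and I rank midnight lowest without giving a figure.

6. Decision: charge at once at 90 °C and warm at 6.0 s, as in noon.

The forecast also names noon, with 31.7%, 19.9%, 35.3% and 31.1% for spring, midnight, noon and dusk, on the ground that “starting cold with everything together saves reagent”.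

The simulation gives noon highest, with 31.8%, 20.0%, 35.4% and 31.6% in the same order. In noon, coupling ran cold up to 6.00 s, leaving 29.8% of the first end groups with 0.107 mM of decomposed reagent formed; after warming, links fell from 43.7% to 35.4% as isomer rose to 43.8%. In midnight, decomposition ran while first end groups were still arriving, and 0.536 mM of decomposed reagent stood at 10.0 s. Spring kept 27.2% of its first end groups against my 28.3%. Midnight's coupled and lost amounts read as a mean level of 0.179 mM, lower than 0.500 mM.

In the neighbour flask, midnight with 0.40 mM of first end groups, the level read from midnight scales with the charge to 0.0716 mM, below break-even. The share goes from 45.9% in midnight to 25.4% in the neighbour, so midnight's 20.0% scales to 11.1% links. The computed result for the neighbour is 15.4%, higher than this estimate.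

Its constants were chosen freely; what happens was integrated by code.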